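(Readings and results stem from a simulated flask with constants of no real substance; scatter was added.)

Left-handed substrate was still in the gamma flask when the readings of its left-handed product flattened. I started from that leftover, and the questions are below the runs.

in all of them: left-handed substrate 0.82 M; right-handed substrate 0.82 M; added ligand 17 mM
- eta: reagent 0.82 M; free catalyst 15 mM; run made earlier
- gamma: reagent 0.82 M; free catalyst 56 mM; run made earlier
- dawn: reagent 0.820 M; free catalyst 12 mM; time 10 min
- autumn: reagent 0.820 M; free catalyst 25 mM; time 10 min
- dusk: reagent 0.820 M; free catalyst 50 mM; time 10 min

| run | time / min | left-handed product / % | right-handed product / % |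
|---|---|---|---|
| eta | 0.500 | 5.8 | 0.5 |
| eta | 1.00 | 8.9 | 0 |
| eta | 1.50 | 10.6 | 0 |
| eta | 2.50 | 9.6 | 0.4 |
| eta | 4.00 | 10.8 | 1.0 |
| eta | 8.00 | 9.0 | 3.1 |
| gamma | 1.33 | 26.4 | 0 |
| gamma | 2.50 | 27.9 | 0.1 |
| gamma | 4.00 | 29.2 | 2.4 |
| gamma | 5.00 | 28.0 | 1.0 |
| gamma | 6.00 | 30.1 | 0 |
| gamma | 8.00 | 30.7 | 1.8 |

(each reading ± 1 percentage point)

- free catalyst is single-handed; left-handed substrate and right-handed substrate are mirror images of each other, charged as a racemate, each of them at the stated concentration
- the analysis behind the earlier runs scatters by 1 percentage point, standard deviation
- an excess is the difference of the two amounts in percent of their sum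
- "hardly changes" means that all values lie within two and a half points (for a concentration: within two and a half percent of the largest)

* excess of left-handed product over right-handed product at the end for dawn, autumn, dusk, in this order
* how that number moves from the first to the last of them (hardly changes / rises, then falls / falls all the way / rises all the way / falls, then rises)

From 2.50 min to 8.00 min, gamma's left-handed product averaged 29.2% and its right-handed product 1.06%. That left 20.8% of the substrates charged as left-handed substrate. So what needed explaining was less the stall than how the two products share whatever conversion a flask reaches.

I supposed that both mirror-image substrates use the same catalyst and reagent, each at a rate proportional to its own amount. Let L and D be the amounts of left-handed and right-handed substrate, k_L and k_D their rate constants, and g(t) the unknown common factor of catalyst and reagent: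

dL/dt = −k_L g(t) L, dD/dt = −k_D g(t) D

Dividing the two removes g(t), and integrating gives a closed form, whenever the catalyst stops:

ln(L_start/L) = s ln(D_start/D)

Each substrate is 0.5 of the charge, so gamma's averages give

s = ln(0.5/(0.5 − P))/ln(0.5/(0.5 − Q)) = 40.9

This s is the selectivity factor, the rate constant of the left-handed substrate over that of the right-handed one. It is a rough reading, since Q rests on values near zero that scatter by 1 percentage point.

Now the run in slow motion. In the first instants L equals D, so the products form in the ratio s and the excess is (s − 1)/(s + 1) = 95.2%. In the middle, L falls while D barely moves, so the ratio s·L/D sinks and the excess slides down. At the end I took the products to stop and the excess to stay where it stood, which for gamma read 93.0% from the averages.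

Dusk had 50 mM of catalyst, less than gamma's 56 mM, so I expected it to stop short of gamma's conversion. Dawn, with the least catalyst, should stay nearer the start. My row therefore lay between 93.0% and 95.2%, which are 2.2 points apart, and I expected the excess to hardly change.

The forecast differed: 64%, 76% and 86%, so that the excess rises all the way, on the ground that “a growing plateau dilutes a fixed leak”.

The flasks gave 95.7%, 95.2% and 94.3% for dawn, autumn and dusk: the excess hardly changes. In dawn, just after the start, the left-handed path used reagent 50 times as fast as the right-handed path.

    reagent + free catalyst + left-handed substrate → free catalyst + left-handed product (k = 1.10 L² mol⁻² s⁻¹)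
    reagent + free catalyst + right-handed substrate → free catalyst + right-handed product (k = 0.0220 L² mol⁻² s⁻¹)
    free catalyst + added ligand ⇌ idle complex, settled at all times (K = 72.0 L mol⁻¹)
    reagent + free catalyst → spent catalyst (k = 0.0660 L mol⁻¹ s⁻¹)

Carrying s = 40.9 over, dawn kept 82% of its left-handed substrate, which gives 0.242% right-handed product, and it held 0.200%. Dusk kept 44%, which gives 1.01%, and at 10.0 min it held 0.825%.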